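Remark on numbering: ring positions C1–C6 (C1 = carbonyl carbon, C5 = carbinol carbon carrying the chain) and chain positions C1′–C19′ of the target are used as locants for all intermediates. (E)-Hex-3-en-1-ol, 1,12-dibromododecane and 2-hydroxy-5-methoxybenzaldehyde are taken as purchasable.

## Analysis of the target

The target 15 is a cyclohex-2-en-1-one (C1=O, C2=C3) with a secondary carbinol at C4, a fully substituted carbinol at C5 and a methylene at C6. C5 also carries an unbranched C19 chain whose only functional group is the (E)-C16′=C17′ alkene. The SMILES decodes to (4R,5S), which places the two hydroxyl groups cis on the ring. The ring oxygens sit at C1, C4 and C5, with C1 and C4 para to each other and the chain on the carbon ortho to C4. The carbocycle is therefore the formal C5–C6 hydrate of the keto tautomer of a 2-alkylhydroquinone, that is, a dearomatised benzene ring. This is also the main liability: C5–OH is β to the ketone and C6–H is acidic, so acid or base causes dehydration or retro-aldol opening, and the resulting 4-hydroxydienone tautomerises irreversibly to the flat arene, erasing both stereocentres. The hard bond is C5–O at the quaternary centre, which must be made cis to C4–O and in one absolute sense. The remote (E)-alkene rules out hydrogenation, peracids and osmium-based dihydroxylation once the chain is in place, so ring oxidants must be directed, and the last operations must be near neutral.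

## Retrosynthetic reasoning

**15 ⇒ 14.** The C6–H bond is traded for a C6–O bond, giving the cis-epoxy enone 14, in which the C5 oxygen is tied to C6 as an α,β-epoxy ketone. The β-hydroxy ketone is then released by a single-electron reduction at low temperature in a neutral medium. The C5–O bond is never broken in this step, so no stereocentre is at risk.

**14 ⇒ 13.** The C1 carbonyl is taken back to a dimethyl ketal. A free C4 hydroxyl and a C1 carbonyl can coexist only once C5=C6 is no longer an alkene; before that the pair would be a tautomer of the aromatic ring. The ketal therefore has to stay until the epoxide is in place.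

**13 ⇒ 12.** The C5–O and C6–O bonds of the epoxide are cut, giving the bis-allylic alcohol 12. In the forward direction the C4 hydroxyl directs a metal-bound peroxide to its own face of the trisubstituted C5=C6 alkene. This sets C5 relative to C4 and needs no reagent that would see the chain alkene.

**12 ⇒ 11.** The C4–H bond is cut, giving the cross-conjugated dienone 11. The forward reaction is the only reagent-controlled stereochemical event of the route: an oxazaborolidine-catalysed borane reduction that distinguishes the α-branched alkenyl arm (C5 side) from the unbranched one (C3 side).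

**11 ⇒ 10 (key disconnection).** The C1–OMe bond of the ketal is cut and the ring is re-aromatised to phenol 10. The ring substitution of 15 maps atom for atom onto 10: C4–O is the phenol oxygen, C1–O the anisole oxygen, C5 the alkyl-bearing carbon. Forward, an iodine(III) oxidant in an alcohol solvent converts a flat, achiral arene with no stereocentre into a ring that has all six carbons at the oxidation pattern of the target and two differentiated prochiral elements. The chain is attached at the arene stage, where a C–C bond next to the future quaternary carbon is easy to form.

**10 ⇒ 9 ⇒ 5 + 6.** The benzylic C–O bond is removed and the C1′–C2′ bond is cut. The aldehyde carbon of 6 becomes C1′, so that a C18 Grignard reagent from 5 completes the C19 chain. The benzylic oxygen left behind by the addition is removed by ionic hydrogenation.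

**5 ⇒ 2 + 3; 2 ⇒ 1.** The C13′–C14′ bond is cut by an sp3–sp3 copper-catalysed Grignard coupling. The (E)-alkene is bought with 1, not made, and is carried untouched through every later step.

## Alternatives that were turned down

**Alternative 1:** (the textbook route) Disconnection of C2=C3 by ring-closing metathesis. The forward key step would be closure of the acyclic dienone diol A1 with a ruthenium carbene, after an osmium-catalysed asymmetric dihydroxylation had set C4 and C5. It was turned down for three reasons.
- The chain C16′=C17′ alkene is a competent metathesis partner, so secondary metathesis would truncate the chain, scramble E/Z or close a macrocycle.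
- The dihydroxylation cannot tell the chain alkene from the ring precursor alkene, so the chain alkene would have to be introduced late or masked.
- A1 combines a vinyl ketone with an acyclic β-hydroxy ketone (polymerisation, retro-aldol), which forces protecting groups and pushes the count well above ten steps.

**Alternative 2:** Both C–O bonds at C4 and C5 formed at once on an arene by an enzyme. The forward key step would be whole-cell ipso,ortho cis-dihydroxylation of benzoic acid A2 by a benzoate 1,2-dioxygenase (Rieske non-haem iron dioxygenase) to the diol acid A3. The (1S,2R) centres of A3 map exactly, in relative and absolute sense, onto C5 and C4 of 15. It was turned down because A3 lacks everything else the target needs.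
- The carboxyl carbon must become C1′ and be joined to a C18 chain at a neopentyl position, next to a tertiary carbinol and a diene that aromatises on any ionisation.
- The C1 ketone must be placed on the internal diene carbon with hydrogen going to C6. Electrophilic oxidants attack the diene termini, and the terminus next to the quaternary carbon is the hindered one, so this oxygenation runs against both steric and electronic bias and would need a multi-step transposition.
- The enzymatic step would be followed by eight or more steps, which costs more than the stereochemical gain.

**Alternative 3:** Direct formation of the C5–O bond by ortho-hydroxylative dearomatisation of phenol 10. The forward key step would be enantioselective oxygen transfer to the alkyl-bearing ortho carbon (chiral iodine(V) reagent or flavin-dependent monooxygenase) to give the o-quinol A4. A syn 1,2-reduction of its carbonyl and hydrolysis of its enol ether would then reach 15 in three steps from 10. It was turned down for four reasons.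
- The oxidant would have to choose the substituted ortho carbon over the para carbon, where iodine reagents normally react (leading to 11), and over the free ortho carbon.
- o-Quinols of this type dimerise by [4+2] cycloaddition.
- The known enzymes of this class need resorcinol-type, carbonyl-substituted substrates.
- In the endgame the tertiary C5 hydroxyl would be allylic to a methyl enol ether. The acid needed to hydrolyse that ether would ionise C5–O (Stork–Danheiser-type transposition) and aromatise the ring.

Key step: step 5

## Route

Step 1
Reactants: 1 (3E)-hex-3-en-1-ol
Product: 2 (3E)-1-bromohex-3-ene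
Conditions: CBr4 (1.2 equiv), PPh3 (1.25 equiv), CH2Cl2, 0 → 20 °C
Reagents that add atoms: carbon tetrabromide, BrC(Br)(Br)Br
Why: Appel reaction; bromide displaces the alkoxyphosphonium of the primary alcohol in an SN2 step under neutral conditions, so the homoallylic (E)-alkene is neither shifted nor isomerised.

Step 2
Reactants: 2 (3E)-1-bromohex-3-ene; 3 1,12-dibromododecane
Product: 5 (3E)-18-bromooctadec-3-ene, via (3E)-hex-3-en-1-ylmagnesium bromide 4 (not isolated)
Conditions: Mg, THF, 40 °C; then added to 3 (3 equiv), Li2CuCl4 (3 mol %), THF, −10 → 20 °C
Reagents that add atoms: none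
Why: Copper-catalysed sp3–sp3 cross-coupling of a Grignard reagent with a primary alkyl bromide forms C13′–C14′; the excess of symmetrical 3 keeps double coupling minor and is recovered. The homoallylic Grignard reagent should keep its alkene geometry under these conditions.

Step 3
Reactants: 5 (3E)-18-bromooctadec-3-ene; 6 2-hydroxy-5-methoxybenzaldehyde
Product: 9 rac-2-[(16E)-1-hydroxynonadec-16-en-1-yl]-4-methoxyphenol, via (15E)-octadec-15-en-1-ylmagnesium bromide 7 (not isolated), via chloromagnesium 2-formyl-4-methoxyphenolate 8 (not isolated)
Conditions: 5, Mg, THF, 45 °C (gives 7); 6, i-PrMgCl (1.0 equiv), THF, −20 °C (gives 8); 7 (1.2 equiv) added to 8, −20 → 0 °C; aq NH4Cl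
Reagents that add atoms: none
Why: Grignard 1,2-addition to the aldehyde forms C1′–C2′; prior deprotonation of the phenol by a sacrificial Grignard base spares one equivalent of 7. The new carbinol centre is left racemic on purpose because step 4 removes it.

Step 4
Reactants: 9 rac-2-[(16E)-1-hydroxynonadec-16-en-1-yl]-4-methoxyphenol
Product: 10 4-methoxy-2-[(16E)-nonadec-16-en-1-yl]phenol
Conditions: Et3SiH (3 equiv), CF3CO2H (5 equiv), CH2Cl2, 0 °C
Reagents that add atoms: none
Why: Ionic hydrogenation; acid ionises the o-hydroxybenzylic alcohol to an o-quinone-methide-like cation that takes hydride from the silane, and any styrene formed by proton loss re-enters the same cation. The isolated 1,2-dialkyl alkene is not basic enough to be protonated under these conditions.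

Step 5
Reactants: 10 4-methoxy-2-[(16E)-nonadec-16-en-1-yl]phenol
Product: 11 4,4-dimethoxy-2-[(16E)-nonadec-16-en-1-yl]cyclohexa-2,5-dien-1-one
Conditions: PhI(OAc)2 (1.1 equiv), dry MeOH/CH2Cl2 (3:1), 0 °C
Reagents that add atoms: methanol, CO
Why: Ligand exchange of the phenol on iodine(III) gives an aryloxy-λ3-iodane, which loses iodobenzene in a two-electron step to a phenoxenium ion that is in essence the O-methyl oxocarbenium ion of C1; methanol adds there and the dimethyl ketal results. The closest known reaction type is the hypervalent-iodine oxidation of 4-alkoxyphenols to p-quinone monoketals, which tolerates 2-alkyl groups. No ring is closed: the carbocycle is inherited from the arene, and the step creates its functional pattern, namely the C4 carbonyl, the masked C1 carbonyl, the C2=C3 alkene and the trisubstituted C5=C6 alkene, all in their final positions. No stereocentre is formed; the product is achiral but presents the two prochiral elements from which C4 (step 6, catalyst control) and C5 (step 7, direction by the C4 hydroxyl) are then set. The step needs para rather than ortho capture of the cation, which the para methoxy group secures by localising the positive charge on C1. It also needs chemoselectivity for the phenol over the chain alkene, which should hold because the iodine(III) reagent is not acid-activated and isolated alkenes do not react with it at 0 °C. Dry methanol keeps water from competing and giving the quinone, and the co-solvent keeps the lipid in solution.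

Step 6
Reactants: 11 4,4-dimethoxy-2-[(16E)-nonadec-16-en-1-yl]cyclohexa-2,5-dien-1-one
Product: 12 (1R)-4,4-dimethoxy-2-[(16E)-nonadec-16-en-1-yl]cyclohexa-2,5-dien-1-ol
Conditions: (S)-2-methyl-CBS-oxazaborolidine (0.2 equiv), catecholborane (1.5 equiv), toluene, −78 °C; cold aq NaOH wash
Reagents that add atoms: none
Why: Corey–Bakshi–Shibata reduction; the carbonyl binds the catalyst boron anti to its larger, α-branched alkenyl arm (C5 side) and hydride is delivered to the Si face, which should give the 4R carbinol in a clean 1,2-sense. Catecholborane at −78 °C does not hydroborate the chain alkene, and the basic work-up protects the acid-labile dienol ketal.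

Step 7
Reactants: 12 (1R)-4,4-dimethoxy-2-[(16E)-nonadec-16-en-1-yl]cyclohexa-2,5-dien-1-ol
Product: 13 (1R,2R,6R)-5,5-dimethoxy-1-[(16E)-nonadec-16-en-1-yl]-7-oxabicyclo[4.1.0]hept-3-en-2-ol
Conditions: VO(acac)2 (5 mol %), t-BuOOH (1.1 equiv, decane), CH2Cl2, 0 °C
Reagents that add atoms: tert-butyl hydroperoxide, CC(C)(C)OO
Why: Vanadium-catalysed hydroxyl-directed epoxidation of an allylic alcohol; the alkoxo vanadium(V) alkylperoxide reaches only the face that carries the C4 oxygen, so C5–O is formed cis to C4–OH, which fixes C5 (S in 15). Of the two ring alkenes the trisubstituted C5=C6 is the more nucleophilic, and the chain alkene has no directing group and should be left alone.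

Step 8
Reactants: 13 (1R,2R,6R)-5,5-dimethoxy-1-[(16E)-nonadec-16-en-1-yl]-7-oxabicyclo[4.1.0]hept-3-en-2-ol
Product: 14 (1R,5R,6R)-5-hydroxy-6-[(16E)-nonadec-16-en-1-yl]-7-oxabicyclo[4.1.0]hept-3-en-2-one
Conditions: PPTS (0.1 equiv), acetone/H2O (10:1), 0 → 20 °C
Reagents that add atoms: water, O
Why: Acid-catalysed ketal hydrolysis through an allyl-stabilised oxocarbenium ion; an enone dimethyl ketal cleaves under much milder acid than the epoxide opens, as in epoxyquinol chemistry. No stereocentre is touched.

Step 9
Reactants: 14 (1R,5R,6R)-5-hydroxy-6-[(16E)-nonadec-16-en-1-yl]-7-oxabicyclo[4.1.0]hept-3-en-2-one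
Product: 15 (4R,5S)-4,5-dihydroxy-5-[(16E)-nonadec-16-en-1-yl]cyclohex-2-en-1-one
Conditions: SmI2 (2.2 equiv), THF/MeOH (4:1), −78 °C; pH 7 phosphate buffer
Reagents that add atoms: none
Why: Samarium(II) reduction of an α,β-epoxy ketone; the ketyl expels the oxygen from Cα (C6), a second electron gives the samarium enolate, and methanol protonates it to the β-hydroxy ketone. The C5–O bond is never broken, so C5 keeps its configuration, and the cold neutral medium avoids dehydration to the aromatic ring.

## Compound list

1 | (3E)-hex-3-en-1-ol | CC/C=C/CCO | starting material
2 | (3E)-1-bromohex-3-ene | CC/C=C/CCBr | intermediate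
3 | 1,12-dibromododecane | BrCCCCCCCCCCCCBr | starting material
4 | (3E)-hex-3-en-1-ylmagnesium bromide | CC/C=C/CC[Mg]Br | intermediate
5 | (3E)-18-bromooctadec-3-ene | CC/C=C/CCCCCCCCCCCCCCBr | intermediate
6 | 2-hydroxy-5-methoxybenzaldehyde | COc1ccc(O)c(C=O)c1 | starting material
7 | (15E)-octadec-15-en-1-ylmagnesium bromide | CC/C=C/CCCCCCCCCCCCCC[Mg]Br | intermediate
8 | chloromagnesium 2-formyl-4-methoxyphenolate | COc1ccc(O[Mg]Cl)c(C=O)c1 | intermediate
9 | rac-2-[(16E)-1-hydroxynonadec-16-en-1-yl]-4-methoxyphenol | CC/C=C/CCCCCCCCCCCCCCC(O)c1cc(OC)ccc1O | intermediate
10 | 4-methoxy-2-[(16E)-nonadec-16-en-1-yl]phenol | CC/C=C/CCCCCCCCCCCCCCCc1cc(OC)ccc1O | intermediate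
11 | 4,4-dimethoxy-2-[(16E)-nonadec-16-en-1-yl]cyclohexa-2,5-dien-1-one | CC/C=C/CCCCCCCCCCCCCCCC1=CC(OC)(OC)C=CC1=O | intermediate
12 | (1R)-4,4-dimethoxy-2-[(16E)-nonadec-16-en-1-yl]cyclohexa-2,5-dien-1-ol | CC/C=C/CCCCCCCCCCCCCCCC1=CC(OC)(OC)C=C[C@H]1O | intermediate
13 | (1R,2R,6R)-5,5-dimethoxy-1-[(16E)-nonadec-16-en-1-yl]-7-oxabicyclo[4.1.0]hept-3-en-2-ol (epoxide cis to the hydroxyl) | CC/C=C/CCCCCCCCCCCCCCC[C@]12O[C@H]1C(OC)(OC)C=C[C@H]2O | intermediate
14 | (1R,5R,6R)-5-hydroxy-6-[(16E)-nonadec-16-en-1-yl]-7-oxabicyclo[4.1.0]hept-3-en-2-one (epoxide cis to the hydroxyl) | CC/C=C/CCCCCCCCCCCCCCC[C@]12O[C@H]1C(=O)C=C[C@H]2O | intermediate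
15 | (4R,5S)-4,5-dihydroxy-5-[(16E)-nonadec-16-en-1-yl]cyclohex-2-en-1-one | CC/C=C/CCCCCCCCCCCCCCC[C@]1(O)CC(=O)C=C[C@H]1O | target

## Step count and risk

Total step count: 9. Longest linear sequence: 9 steps (1 → 15); 3 and 6 are purchased and enter in steps 2 and 3.

**Step 5 (key step).** The most likely failures are incomplete conversion, because the C19 lipid is poorly soluble in methanol, and over-oxidation with loss of the methyl group if traces of water compete with methanol for the cation. The fallback reverses the order of dearomatisation and chain attachment; it sets out from 5 and returns at 11. Commercial 2-bromo-4-methoxyphenol, a small methanol-soluble arene, is dearomatised under the same iodine(III) conditions to 2-bromo-4,4-dimethoxycyclohexa-2,5-dien-1-one F1. In parallel the Grignard reagent 7 made from 5 is extended by one carbon with (chloromethyl)boronic acid pinacol ester (Matteson homologation: ate complex, then 1,2-shift with loss of chloride) to 2-[(16E)-nonadec-16-en-1-yl]-4,4,5,5-tetramethyl-1,3,2-dioxaborolane F2. A Suzuki–Miyaura sp2–sp3 coupling of F1 with F2 (Pd(dppf)Cl2, Ag2O, K2CO3, THF, 65 °C) should then give 11, and steps 3 and 4 are no longer needed.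

**Step 6.** Facial discrimination may be poor because both carbonyl substituents are alkenyl arms that differ only in α-branching, and the dienol may re-aromatise by acid-triggered loss of methanol during isolation. The fallback replaces asymmetric catalysis by resolution; it sets out from 11 and returns at 12. Luche reduction (NaBH4, CeCl3, MeOH, −78 °C) gives rac-4,4-dimethoxy-2-[(16E)-nonadec-16-en-1-yl]cyclohexa-2,5-dien-1-ol F3. Lipase-catalysed transesterification (Burkholderia cepacia lipase, vinyl acetate, MTBE, 20 °C) should acylate the (R)-enantiomer, in which the alkyl-bearing arm is the large group, to (1R)-4,4-dimethoxy-2-[(16E)-nonadec-16-en-1-yl]cyclohexa-2,5-dien-1-yl acetate F4. F4 is separated from the unreacted (S)-alcohol and methanolysed (K2CO3, MeOH, 0 °C) to 12.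

**Step 7.** Oxidation of the bis-allylic carbinol back to the dienone, Lewis-acid-induced aromatisation and a second epoxidation of the C2=C3 alkene all compete with the desired oxygen transfer. The fallback forms the same epoxide without any oxidant for the carbinol; it sets out from 12 and returns at 13. The lithium alkoxide of 12 (n-BuLi, THF, −78 °C) is carboxylated with CO2 and the carbonate is cyclised with iodine onto C5=C6. Iodonium formation is reversible, and only the alkene with an internal nucleophile is trapped (5-exo, oxygen to the more substituted C5, cis ring fusion). This gives (3aR,4S,7aR)-4-iodo-5,5-dimethoxy-3a-[(16E)-nonadec-16-en-1-yl]-3a,4,5,7a-tetrahydro-1,3-benzodioxol-2-one F5, a cyclic carbonate across O4/O5 with the C6 iodide on the opposite face. K2CO3 in methanol cleaves the carbonate, and the freed C5 alkoxide displaces the trans iodide to close the cis epoxide 13.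

**Step 9.** Electron transfer to the enone, with reduction of C2=C3 or expulsion of the C4 hydroxyl, may compete with epoxide fragmentation, and the product may dehydrate towards the arene during work-up. The fallback opens the epoxide before any enone exists; it sets out from 13 and returns at 15. LiEt3BH (THF, 0 → 20 °C) delivers hydride to C6, the only epoxide carbon open to SN2 attack, to give (1S,2R)-5,5-dimethoxy-1-[(16E)-nonadec-16-en-1-yl]cyclohex-3-ene-1,2-diol F6. Mild ketal hydrolysis (PPTS, wet acetone, 0 °C) then gives 15.

## Further compounds

F1 | step 5 | 2-bromo-4,4-dimethoxycyclohexa-2,5-dien-1-one | COC1(OC)C=CC(=O)C(Br)=C1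
F2 | step 5 | 2-[(16E)-nonadec-16-en-1-yl]-4,4,5,5-tetramethyl-1,3,2-dioxaborolane | CC/C=C/CCCCCCCCCCCCCCCB1OC(C)(C)C(C)(C)O1
F3 | step 6 | rac-4,4-dimethoxy-2-[(16E)-nonadec-16-en-1-yl]cyclohexa-2,5-dien-1-ol | CC/C=C/CCCCCCCCCCCCCCCC1=CC(OC)(OC)C=CC1O
F4 | step 6 | (1R)-4,4-dimethoxy-2-[(16E)-nonadec-16-en-1-yl]cyclohexa-2,5-dien-1-yl acetate | CC/C=C/CCCCCCCCCCCCCCCC1=CC(OC)(OC)C=C[C@H]1OC(C)=O
F5 | step 7 | (3aR,4S,7aR)-4-iodo-5,5-dimethoxy-3a-[(16E)-nonadec-16-en-1-yl]-3a,4,5,7a-tetrahydro-1,3-benzodioxol-2-one | CC/C=C/CCCCCCCCCCCCCCC[C@@]12OC(=O)O[C@@H]1C=CC(OC)(OC)[C@H]2I
F6 | step 9 | (1S,2R)-5,5-dimethoxy-1-[(16E)-nonadec-16-en-1-yl]cyclohex-3-ene-1,2-diol | CC/C=C/CCCCCCCCCCCCCCC[C@]1(O)CC(OC)(OC)C=C[C@H]1O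
A1 | alternative 1 | (5S,6R)-5,6-dihydroxy-5-[(16E)-nonadec-16-en-1-yl]octa-1,7-dien-3-one | CC/C=C/CCCCCCCCCCCCCCC[C@]([C@H](O)C=C)(O)CC(=O)C=C
A2 | alternative 2 | benzoic acid | OC(=O)c1ccccc1
A3 | alternative 2 | (1S,2R)-1,2-dihydroxycyclohexa-3,5-diene-1-carboxylic acid | OC(=O)[C@]1(O)C=CC=C[C@H]1O
A4 | alternative 3 | (6S)-6-hydroxy-4-methoxy-6-[(16E)-nonadec-16-en-1-yl]cyclohexa-2,4-dien-1-one | CC/C=C/CCCCCCCCCCCCCCC[C@]1(O)C=C(OC)C=CC1=O
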